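Atom numbering used throughout (germacrane convention): C1 free carbinol, C2 ring methylene, C3 acetoxy carbon, C4=C5 olefin with C15 (hydroxymethyl) on C4, C6 lactone carbinol, C7 ring-fusion carbon, C8 angelate carbon, C9=C10 olefin with C14 (methyl) on C10, C11 lactone α-carbon, C12 lactone carbonyl, C13 exocyclic methylene. TBS = tert-butyldimethylsilyl, TES = triethylsilyl, PMB = 4-methoxybenzyl.

## Analysis of the target

Compound 37 is a germacranolide: a ten-membered carbocycle (C1–C10) fused at C6–C7 to an α-methylene-γ-butyrolactone whose oxygen sits on C6. Both ring olefins, C4=C5 and C9=C10, are trisubstituted and have their ring carbons cis. There are five stereocentres, (1S,3S,6S,7S,8R) in this numbering. C6, C7 and C8 are contiguous: H6 and H7 are trans on the lactone, and O8 is syn to C11 when C6–C7–C8–C9 is drawn as a zigzag. C1 and C3 form a separate anti-1,3-diol across the C2 methylene. Three acyl groups must end up on three specific oxygens (lactone on O6, angelate on O8, acetate on O3) while O1 and O15 stay free. The angelate isomerises easily to the tiglate, the methylene lactone is a Michael acceptor, and the allylic esters can migrate or ionise. The synthesis is hard for two reasons: a ten-membered ring with two cis-trisubstituted olefins has to be closed, and a C1 ketone standing cis to a free C8 hydroxyl would close to a hemiketal and aromatise to a furan, which restricts the order of events. The strategy rests on the segment C1(OH)–C2H2–C3(OAc): an anti-1,3-diol monoacetate is exactly what an Evans–Tishchenko reduction of a C3-hydroxy C1-ketone gives, so the ring has an aldol retron across C2–C3.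

## Retrosynthetic reasoning

37 to 36. Only the C15 silyl ether is removed last. Keeping O15 masked until the end prevents the primary allylic alcohol from competing as an acyl acceptor or being oxidised. The forward step must cleave Si–O without moving the C3 acetate.

36 to 34. The C1–H bond and the acetyl–O3 bond are disconnected together (Evans–Tishchenko). This sets C1 from C3, distinguishes O1 from O3 without a protecting group, and leaves a β-hydroxy ketone as the precursor. The forward step has to deliver hydride 1,2 to an enone inside the ring and must not trigger retro-aldol opening.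

34 to 32. The ring is opened at C2–C3. C2 is the only methylene of the ring and carries no stereocentre, so the closure creates a single new stereocentre (C3). Both ends are already at the oxidation levels the next step needs (C1 ketone, C3 aldehyde). Bonds such as C7–C8 or C5–C6 bear stereocentres that are better set before the ring exists. The forward reaction needs an enolate located at C2 only, in a molecule with other acidic positions (C14, H8, H7) and three base-sensitive esters. It is therefore generated reductively from the bromide in 32, not by deprotonation.

32 to 31 to 30. The C3 aldehyde is unveiled last, from the PMB ether of 30 via alcohol 31. The enal with its formyl group cis to C6 is configurationally fragile and should meet as few reagents as possible.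

30 to 29 to 27 + 28. C1 and C2 are attached at C10 as the enol ether of 29 by a Stille coupling of iodide 27 with 28. Bromination of the enol ether gives the bromomethyl ketone without any base. The C10 iodide serves as an inert placeholder so that no C1 ketone exists while O8 is free.

27 to 24 + 25. The angelate C–O bond is cut; the acid 25 is introduced intact on the only free hydroxyl of 24.

24 to 18 + 22. The C7–C8 bond joins the two halves. Making it by allylation with the cyclic 2-(bromomethyl)acrylate 18 creates the methylene lactone and two stereocentres (C7, C8) under control of C6. Because the lactone is already closed on O6 before the C8 hydroxyl exists, the isomeric 7,8-lactone is excluded. The forward step must add on the face opposite the C6 substituent and pass through a closed transition state.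

18 to 17 to 16 to 15. The bromide comes from alcohol 17 and its silyl ether 16. The lactone (C11–C12 and C12–O6 bonds) is cut back to the cis iodo alcohol 15 by a carbonylative ring closure, which needs no protecting group on O6.

15 to 13 to 9 + 11. The C11 iodide comes from directed hydroalumination of alkyne 13. The C6–C7 bond is made by enantioselective alkynylation of enal 9 with 11, the only reagent-controlled stereocentre of the route. C7 and C8 (step 14), C3 (step 20) and C1 (step 21) all descend from it.

9 to 8 to 4 + 7, and 4 to 2 to 1. The C3–C4 bond is made by Stille coupling of iodide 4 with stannane 7. The geometry of C4=C5 comes from hydroalumination–iodination of 2: the iodine lands cis to the free hydroxymethyl (future C6), so the carbon that replaces it is C3 and the silyloxymethyl already present is C15. Diol 1 supplies C6, C5, C4 and C15.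

22 to 21 to 19; 7 from 5 + 6; 11 from 10. The same hydroalumination–iodination on 19 gives the C8–C9=C10(C14) unit with iodine cis to C8. The two reagents 7 and 11 are each one step from commercial materials.

## Alternatives that were turned down

Alternative 1: The C7–C8 bond would be formed by a Wittig–Still [2,3]-sigmatropic ring contraction. O8 is first tied to C13 as an allyl ether inside a thirteen-membered ring with tributyltin on C8. Tin–lithium exchange with n-BuLi then gives a C8 carbanion that attacks C7 while the O–C13 bond breaks. The product is A1, the ten-membered carbocycle with a free C8 hydroxyl and the C11=C13 methylene.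
- For: the most crowded bond of the molecule forms through a tight five-membered transition state that relays configuration to C7 and C8. The difficult ten-membered closure is replaced by closure of a larger ring and contraction. On stereocontrol at the bond it makes, this is stronger than the chosen closure, whose C3 outcome rests on conformational bias alone.
- Against: the organolithium step forces every oxygen to be an ether. A1 carries five protecting groups of three kinds, and C12 is at the alcohol oxidation level. The lactone must still be made by oxidation and closure, O8 angeloylated, O1 and O3 told apart and acetylated selectively, and the ethers removed in order, roughly eight to ten steps after the key step. A configurationally defined α-alkoxystannane and a macrocyclic etherification are needed first, and [1,2]-shift competes with the [2,3]-shift.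
- In its place, the chosen route closes the ring with every acyl group already installed and finishes in two steps, one of which sets C1 and places the acetate together.

Alternative 2: No skeletal bond is made in the key step. A cis-fused decalin-1,6-diol derived from carvone is cleaved at C1–C6 by Pb(OAc)4 buffered with K2CO3, through a cyclic lead diester, releasing the ten-membered dienedione A2.
- For: ring formation is a fragmentation with no entropic penalty and no high dilution, and both cis olefins are inherited from six-membered rings and cannot have the wrong geometry. On certainty of obtaining the ring this is clearly stronger than the chosen step.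
- Against: A2 has ketones at both C1 and C6, and both must be reduced stereoselectively in a flexible ring. C6 must give the alcohol that lactonises trans and C1 the alcohol anti to the C3 acetate, with no free hydroxyl left to direct either hydride. The C3 acetate is β to the C1 ketone and prone to elimination, and C7 is α to the C6 ketone and epimerisable. The fully substituted decalin with C3, C7 and C8 in place needs a long linear construction, and the carvone skeleton lacks the C15 oxygen.
- In its place, the chosen route creates the late stereocentres one at a time with a stated control element for each (ring bias for C3, directed hydride for C1) and needs no reduction of an unbiased ketone.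

Alternative 3: The C4=C5 olefin would be formed by an intramolecular Horner–Wadsworth–Emmons reaction. A phosphonoacetate carbon (C4, its ester being the future C15) is deprotonated with LiCl and DBU at high dilution and condenses with a C5 aldehyde to give A3.
- For: this is among the most dependable macrocyclisations, the base is mild, and olefin and ring form together. C1, C3, C6, C7 and C8 are all set beforehand in open-chain intermediates by reagent-controlled reactions. On stereochemical certainty of the carbinol centres it is stronger than the chosen closure.
- Against: the uncertainty moves to the olefin geometry, which is decided by ring strain in the closing step and cannot be corrected afterwards. The phosphonate carbon carries the free C3 carbinol in the β-position (retro-aldol or elimination under base), and the aldehyde is α-oxygenated at C6 and epimerisable. After closure the C15 ester must be reduced, C12 oxidised and lactonised, the PMB group on O8 exchanged for the angelate and O3 acetylated selectively, again about eight steps.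
- In its place, the chosen route fixes both olefin geometries in small open-chain precursors by directed hydroalumination before the ring exists, closes the ring at a methylene, and has a two-step endgame.

Key step: step 20

Assumption: the sense of induction of the ProPhenol ligand in step 7 is assumed; both antipodes are commercial and the one that gives (S)-13 is used.

## Route

Step 1
Reactants: 1 2-butyne-1,4-diol
Product: 2 4-(tert-butyldimethylsilyloxy)but-2-yn-1-ol
Conditions: NaH (1 equiv), THF, 0 °C; then TBSCl, rt (diol in excess)
Reagents that add atoms: tert-butyldimethylsilyl chloride CC(C)(C)[Si](C)(C)Cl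
Why: Monosilylation of a symmetrical diol through its sparingly soluble monosodium alkoxide; the excess diol is recovered.

Step 2
Reactants: 2 4-(tert-butyldimethylsilyloxy)but-2-yn-1-ol
Product: 4 (Z)-4-(tert-butyldimethylsilyloxy)-3-iodobut-2-en-1-ol, via cyclic alkenylaluminate 3 (not isolated)
Conditions: NaAlH2(OCH2CH2OCH3)2 (Red-Al), THF, 0 °C; then I2, −78 °C to 0 °C
Reagents that add atoms: iodine II
Why: Alkoxide-directed trans-hydroalumination places aluminium on the distal alkyne carbon in the five-membered aluminate 3, and iodinolysis with retention puts iodine cis to the hydroxymethyl group. This fixes the later C4=C5 geometry: the iodine marks the position of C3, cis to C6.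

Step 3
Reactants: 5 4-methoxybenzyl alcohol; 6 tributyl(iodomethyl)stannane
Product: 7 tributyl[(4-methoxybenzyloxy)methyl]stannane
Conditions: NaH, THF/DMF, 0 °C to rt
Reagents that add atoms: none
Why: Williamson ether synthesis; the primary iodide next to tin is displaced cleanly by the alkoxide.

Step 4
Reactants: 4 (Z)-4-(tert-butyldimethylsilyloxy)-3-iodobut-2-en-1-ol; 7 tributyl[(4-methoxybenzyloxy)methyl]stannane
Product: 8 (E)-4-(tert-butyldimethylsilyloxy)-3-[(4-methoxybenzyloxy)methyl]but-2-en-1-ol
Conditions: Pd(PPh3)4 (cat.), CuI (cat.), DMF, 60 °C
Reagents that add atoms: none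
Why: Stille coupling with retention of olefin geometry; an α-alkoxymethyl group on tin transfers in preference to butyl and the free hydroxyl is tolerated. The new carbon (C3) is cis to the hydroxymethyl group (C6).

Step 5
Reactants: 8 (E)-4-(tert-butyldimethylsilyloxy)-3-[(4-methoxybenzyloxy)methyl]but-2-en-1-ol
Product: 9 (E)-4-(tert-butyldimethylsilyloxy)-3-[(4-methoxybenzyloxy)methyl]but-2-enal
Conditions: MnO2 (activated, excess), CH2Cl2, rt
Reagents that add atoms: none
Why: Allylic oxidation on MnO2 under neutral conditions, which preserves the geometry of the enal; this matters because its two β-substituents differ only in their protecting groups.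

Step 6
Reactants: 10 prop-2-yn-1-ol
Product: 11 triethyl(prop-2-yn-1-yloxy)silane
Conditions: TESCl, imidazole, CH2Cl2, 0 °C
Reagents that add atoms: triethylsilyl chloride CC[Si](CC)(CC)Cl
Why: Standard silylation; TES is chosen because it can later be removed in the presence of the primary TBS ether.

Step 7
Reactants: 9 (E)-4-(tert-butyldimethylsilyloxy)-3-[(4-methoxybenzyloxy)methyl]but-2-enal; 11 triethyl(prop-2-yn-1-yloxy)silane
Product: 13 (4S,5E)-7-(tert-butyldimethylsilyloxy)-6-[(4-methoxybenzyloxy)methyl]-1-(triethylsilyloxy)hept-5-en-2-yn-4-ol, via alkynylzinc 12 (not isolated)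
Conditions: Me2Zn, (R,R)-ProPhenol (cat.), Ph3PO (cat.), toluene, 0 °C to rt
Reagents that add atoms: none
Why: Catalytic enantioselective alkynylation of an enal with a dinuclear zinc–ProPhenol catalyst: the alkynylzinc 12 adds 1,2 to the aldehyde inside the chiral pocket and sets C6, the only stereocentre of the route fixed by a reagent. The (S) configuration is to be confirmed by NMR analysis of the diastereomeric α-methoxy-α-trifluoromethylphenylacetates before going on.

Step 8
Reactants: 13 (4S,5E)-7-(tert-butyldimethylsilyloxy)-6-[(4-methoxybenzyloxy)methyl]-1-(triethylsilyloxy)hept-5-en-2-yn-4-ol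
Product: 15 (2Z,4S,5E)-7-(tert-butyldimethylsilyloxy)-2-iodo-6-[(4-methoxybenzyloxy)methyl]-1-(triethylsilyloxy)hepta-2,5-dien-4-ol, via cyclic alkenylaluminate 14 (not isolated)
Conditions: NaAlH2(OCH2CH2OCH3)2 (Red-Al), THF, −20 °C to 0 °C; then I2, −78 °C
Reagents that add atoms: iodine II
Why: The same directed trans-hydroalumination–iodination as in step 2, now steered by the C6 alkoxide, so that iodine sits on C11 cis to C6. Low temperature suppresses β-elimination of the silyloxy group to an allene, and the stereocentre is not touched.

Step 9
Reactants: 15 (2Z,4S,5E)-7-(tert-butyldimethylsilyloxy)-2-iodo-6-[(4-methoxybenzyloxy)methyl]-1-(triethylsilyloxy)hepta-2,5-dien-4-ol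
Product: 16 (S)-5-{(E)-3-(tert-butyldimethylsilyloxy)-2-[(4-methoxybenzyloxy)methyl]prop-1-enyl}-3-[(triethylsilyloxy)methyl]furan-2(5H)-one
Conditions: PdCl2(PPh3)2 (cat.), CO (1 atm), K2CO3, THF, rt
Reagents that add atoms: carbon monoxide [C-]#[O+]
Why: Palladium-catalysed cyclocarbonylation: oxidative addition into the C–I bond, CO insertion and capture of the acylpalladium by the cis C6 hydroxyl close the butenolide, with C12 coming from CO. A heterogeneous weak base and room temperature are chosen to limit deprotonation at the doubly allylic C6.

Step 10
Reactants: 16 (S)-5-{(E)-3-(tert-butyldimethylsilyloxy)-2-[(4-methoxybenzyloxy)methyl]prop-1-enyl}-3-[(triethylsilyloxy)methyl]furan-2(5H)-one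
Product: 17 (S)-5-{(E)-3-(tert-butyldimethylsilyloxy)-2-[(4-methoxybenzyloxy)methyl]prop-1-enyl}-3-(hydroxymethyl)furan-2(5H)-one
Conditions: PPTS (cat.), MeOH, 0 °C
Reagents that add atoms: none
Why: Acid-catalysed methanolysis removes the less hindered TES ether much faster than the primary TBS ether.

Step 11
Reactants: 17 (S)-5-{(E)-3-(tert-butyldimethylsilyloxy)-2-[(4-methoxybenzyloxy)methyl]prop-1-enyl}-3-(hydroxymethyl)furan-2(5H)-one
Product: 18 (S)-3-(bromomethyl)-5-{(E)-3-(tert-butyldimethylsilyloxy)-2-[(4-methoxybenzyloxy)methyl]prop-1-enyl}furan-2(5H)-one
Conditions: CBr4, PPh3, CH2Cl2, 0 °C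
Reagents that add atoms: tetrabromomethane BrC(Br)(Br)Br
Why: Appel bromination of the primary allylic alcohol under neutral conditions gives the cyclic 2-(bromomethyl)acrylate needed for the allylation.

Step 12
Reactants: 19 but-2-yn-1-ol
Product: 21 (Z)-3-iodobut-2-en-1-ol, via cyclic alkenylaluminate 20 (not isolated)
Conditions: NaAlH2(OCH2CH2OCH3)2 (Red-Al), THF, 0 °C to rt; then I2, −78 °C
Reagents that add atoms: iodine II
Why: Directed trans-hydroalumination–iodination as in step 2; the iodine on the future C10 is cis to the future C8.

Step 13
Reactants: 21 (Z)-3-iodobut-2-en-1-ol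
Product: 22 (Z)-3-iodobut-2-enal
Conditions: MnO2 (activated, excess), CH2Cl2, rt, dark
Reagents that add atoms: none
Why: Neutral allylic oxidation with retention of the Z geometry; the volatile, light-sensitive aldehyde is used at once.

Step 14
Reactants: 18 (S)-3-(bromomethyl)-5-{(E)-3-(tert-butyldimethylsilyloxy)-2-[(4-methoxybenzyloxy)methyl]prop-1-enyl}furan-2(5H)-one; 22 (Z)-3-iodobut-2-enal
Product: 24 C8 alcohol of the 6,7-trans α-methylene lactone with (Z)-1-hydroxy-3-iodobut-2-enyl on C7 and the C3 PMB and C15 TBS ethers (C6/C7/C8 arranged as in 37), via allylzinc bromide 23 (not isolated)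
Conditions: Zn dust, THF/sat. aq. NH4Cl, 0 °C to rt
Reagents that add atoms: none
Why: Barbier allylation: zinc inserts into the allylic C–Br bond and the allylzinc 23 adds through its γ-carbon (C7) to the aldehyde in a closed chair-like six-membered transition state, which turns the butenolide into the α-methylene lactone. C7 is set by attack on the ring face opposite the C6 substituent (trans lactone). C8 is set because the ring holds C6 trans to the metal-bearing carbon, so the chair with the aldehyde substituent equatorial gives O8 anti to C6, as required. The vinyl iodide is inert to zinc here, and no ketone is present, so the cis-hydroxy olefin cannot close to a furan.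

Step 15
Reactants: 24 C8 alcohol of the 6,7-trans α-methylene lactone; 25 angelic acid
Product: 27 C8 angelate of the 6,7-trans α-methylene lactone with the (Z)-C9=C10 iodo-olefin and the C3 PMB and C15 TBS ethers, via mixed anhydride 26 (not isolated)
Conditions: 2,4,6-Cl3C6H2COCl, Et3N, toluene, rt; then 24, toluene, 80 °C (no DMAP)
Reagents that add atoms: none
Why: Yamaguchi-type esterification through mixed anhydride 26; the hindered trichlorobenzoyl carbonyl directs the alcohol to the angeloyl carbon. No nucleophilic amine catalyst is used, because such catalysts isomerise angelates to tiglates by conjugate addition–elimination.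

Step 16
Reactants: 27 C8 angelate with the (Z)-C9=C10 iodo-olefin; 28 tributyl(1-ethoxyvinyl)stannane
Product: 29 2-ethoxydiene: C10 carries the 1-ethoxyvinyl group (C1 and C2) cis to C8; C8 angelate and C3 PMB and C15 TBS ethers unchanged
Conditions: Pd2(dba)3 (cat.), AsPh3, CuI (cat.), NMP, rt
Reagents that add atoms: none
Why: Stille coupling of the Z-alkenyl iodide with retention; copper co-catalysis and the weakly bound arsine ligand allow room temperature, so that zerovalent palladium does not ionise the allylic lactone or the allylic angelate. C1 and C2 enter only now, after O8 is acylated.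

Step 17
Reactants: 29 2-ethoxydiene
Product: 30 bromomethyl ketone (BrCH2–C1(=O) on C10 with C1 cis to C8) with C8 angelate and C3 PMB and C15 TBS ethers
Conditions: NBS (1.0 equiv), NaHCO3, THF/H2O, 0 °C
Reagents that add atoms: N-bromosuccinimide O=C1CCC(=O)N1Br; water O
Why: Electrophilic bromination of the enol ether at its terminal carbon; water captures the oxocarbenium ion and loss of ethanol gives the bromomethyl ketone directly, with no enolate chemistry. The enol ether is by far the most electron-rich π-system, so one equivalent of NBS is selective.

Step 18
Reactants: 30 bromomethyl ketone PMB ether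
Product: 31 bromomethyl ketone with free C3 hydroxyl (C15 TBS ether and C8 angelate retained)
Conditions: DDQ, CH2Cl2/pH 7 buffer, 0 °C
Reagents that add atoms: none
Why: Oxidative PMB cleavage by hydride abstraction and hydrolysis of the resulting oxocarbenium ion; the silyl ether, the esters and the bromoketone are inert to buffered DDQ.

Step 19
Reactants: 31 bromomethyl ketone with free C3 hydroxyl
Product: 32 seco bromomethyl (Z)-enone (Z)-enal: C2 bromide and C1 ketone; C3 aldehyde cis to C6; C8 angelate; C15 TBS ether; 6,7-trans methylene lactone
Conditions: MnO2 (activated, excess), CH2Cl2, rt; filtered and used directly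
Reagents that add atoms: none
Why: Neutral allylic oxidation gives the enal with its formyl group cis to C6 immediately before ring closure, so that this configurationally labile group is not carried through further steps.

Step 20
Reactants: 32 seco bromomethyl (Z)-enone (Z)-enal
Product: 34 ten-membered C3-hydroxy C1-ketone (C15 TBS ether; C8 angelate; 6,7-trans methylene lactone), via chromium enolate 33 (not isolated)
Conditions: CrCl2 (excess), LiI (cat.), THF, rt; 32 added by syringe pump to about 1 mM
Reagents that add atoms: none
Why: Two single-electron transfers from divalent chromium, accelerated by iodide through the transient iodoketone, cleave the C2–halogen bond and give the trivalent chromium enolate 33, whose nucleophilic carbon is fixed at C2 because no proton transfer is involved. The enolate adds to the C3 aldehyde through a closed six-membered chair-like transition state with chromium bridging both oxygens, and the chromium aldolate resists retro-aldol cleavage and dehydration until work-up. The closest known reaction type is the chromium Reformatsky reaction of α-halo ketones and esters with aldehydes, including its use, and that of the SmI2 variant, for medium and large rings; only the pairing of a Z-enal with a Z-enone in one ring lacks direct precedent. The ten-membered ring closes in the 10-exo-trig mode: C2 attacks the C3 carbonyl carbon and the C=O bond stays outside the ring. The new stereocentre C3 is controlled by the substrate alone: the trans-fused lactone and the two cis olefins leave the seco chain few conformations, and the aldehyde face turned toward C2 in the favoured chair decides the configuration; the 3S alcohol is the one needed, and this is the least predictable element of the route. Chemoselectivity rests on the reagent: divalent chromium reduces the α-halo ketone far faster than it touches the enal, enone, lactone or angelate, and the chromium enolate adds to aldehydes but not to esters or ketones. 1,2-Addition over conjugate addition follows from the closed transition state, and ring closure over oligomerisation is secured by slow addition of 32 to excess CrCl2 at high dilution.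

Step 21
Reactants: 34 ten-membered C3-hydroxy C1-ketone
Product: 36 C15 TBS ether of the target (C3 acetate; free C1 alcohol anti to C3), via hemiacetal 35 (not isolated)
Conditions: SmI2 (cat., premixed with MeCHO), MeCHO (excess), THF, −10 °C
Reagents that add atoms: acetaldehyde CC=O
Why: Evans–Tishchenko reduction: the C3 alkoxide adds to acetaldehyde to give the samarium-bound hemiacetal 35, whose hydride is delivered intramolecularly to the C1 ketone through a six-membered chair-like transition state in which trivalent samarium bridges both oxygens. Hydride therefore arrives from the side of O3, the C1 hydroxyl comes out anti to C3 (1S), and the acetyl group is left on O3. Premixing SmI2 with the aldehyde converts it to the trivalent catalyst, so that no divalent samarium meets the γ-acyloxy enone.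

Step 22
Reactants: 36 C15 TBS ether of the target
Product: 37 target CNP0153210.4
Conditions: HF·pyridine, pyridine, THF, 0 °C to rt
Reagents that add atoms: none
Why: Fluoride-mediated Si–O cleavage under buffered, mildly acidic conditions, chosen so that the C3 acetate does not migrate to O1 or O15 and the angelate and methylene lactone are untouched.

## Compound list

1 | 2-butyne-1,4-diol | OCC#CCO | starting material
2 | 4-(tert-butyldimethylsilyloxy)but-2-yn-1-ol | OCC#CCO[Si](C)(C)C(C)(C)C | intermediate
3 | sodium cyclic alkenylaluminate from 2 (five-membered oxaaluminacycle, two 2-methoxyethoxy groups on Al) | [Na+].COCCO[Al-]1(OCCOC)OCC=C1CO[Si](C)(C)C(C)(C)C | intermediate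
4 | (Z)-4-(tert-butyldimethylsilyloxy)-3-iodobut-2-en-1-ol | OC/C=C(\I)CO[Si](C)(C)C(C)(C)C | intermediate
5 | 4-methoxybenzyl alcohol | COc1ccc(CO)cc1 | starting material
6 | tributyl(iodomethyl)stannane | CCCC[Sn](CCCC)(CCCC)CI | starting material
7 | tributyl[(4-methoxybenzyloxy)methyl]stannane | CCCC[Sn](CCCC)(CCCC)COCc1ccc(OC)cc1 | intermediate
8 | (E)-4-(tert-butyldimethylsilyloxy)-3-[(4-methoxybenzyloxy)methyl]but-2-en-1-ol | OC/C=C(\COCc1ccc(OC)cc1)CO[Si](C)(C)C(C)(C)C | intermediate
9 | (E)-4-(tert-butyldimethylsilyloxy)-3-[(4-methoxybenzyloxy)methyl]but-2-enal | O=C/C=C(\COCc1ccc(OC)cc1)CO[Si](C)(C)C(C)(C)C | intermediate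
10 | prop-2-yn-1-ol | C#CCO | starting material
11 | triethyl(prop-2-yn-1-yloxy)silane | C#CCO[Si](CC)(CC)CC | intermediate
12 | methyl[3-(triethylsilyloxy)prop-1-ynyl]zinc | C[Zn]C#CCO[Si](CC)(CC)CC | intermediate
13 | (4S,5E)-7-(tert-butyldimethylsilyloxy)-6-[(4-methoxybenzyloxy)methyl]-1-(triethylsilyloxy)hept-5-en-2-yn-4-ol | CC[Si](CC)(CC)OCC#C[C@@H](O)/C=C(\COCc1ccc(OC)cc1)CO[Si](C)(C)C(C)(C)C | intermediate
14 | sodium cyclic alkenylaluminate from 13 (Al on C11 and on O6) | [Na+].COCCO[Al-]1(OCCOC)O[C@@H](/C=C(\COCc2ccc(OC)cc2)CO[Si](C)(C)C(C)(C)C)C=C1CO[Si](CC)(CC)CC | intermediate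
15 | (2Z,4S,5E)-7-(tert-butyldimethylsilyloxy)-2-iodo-6-[(4-methoxybenzyloxy)methyl]-1-(triethylsilyloxy)hepta-2,5-dien-4-ol | CC[Si](CC)(CC)OC/C(I)=C/[C@@H](O)/C=C(\COCc1ccc(OC)cc1)CO[Si](C)(C)C(C)(C)C | intermediate
16 | (S)-5-{(E)-3-(tert-butyldimethylsilyloxy)-2-[(4-methoxybenzyloxy)methyl]prop-1-enyl}-3-[(triethylsilyloxy)methyl]furan-2(5H)-one | O=C1O[C@@H](/C=C(\COCc2ccc(OC)cc2)CO[Si](C)(C)C(C)(C)C)C=C1CO[Si](CC)(CC)CC | intermediate
17 | (S)-5-{(E)-3-(tert-butyldimethylsilyloxy)-2-[(4-methoxybenzyloxy)methyl]prop-1-enyl}-3-(hydroxymethyl)furan-2(5H)-one | O=C1O[C@@H](/C=C(\COCc2ccc(OC)cc2)CO[Si](C)(C)C(C)(C)C)C=C1CO | intermediate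
18 | (S)-3-(bromomethyl)-5-{(E)-3-(tert-butyldimethylsilyloxy)-2-[(4-methoxybenzyloxy)methyl]prop-1-enyl}furan-2(5H)-one | O=C1O[C@@H](/C=C(\COCc2ccc(OC)cc2)CO[Si](C)(C)C(C)(C)C)C=C1CBr | intermediate
19 | but-2-yn-1-ol | CC#CCO | starting material
20 | sodium cyclic alkenylaluminate from 19 | [Na+].COCCO[Al-]1(OCCOC)OCC=C1C | intermediate
21 | (Z)-3-iodobut-2-en-1-ol | C/C(I)=C/CO | intermediate
22 | (Z)-3-iodobut-2-enal | C/C(I)=C/C=O | intermediate
23 | allylzinc bromide from 18 (zinc on C13) | O=C1O[C@@H](/C=C(\COCc2ccc(OC)cc2)CO[Si](C)(C)C(C)(C)C)C=C1C[Zn]Br | intermediate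
24 | C8 alcohol: α-methylene-γ-butyrolactone closed on O6, H6/H7 trans; on C6 the (E)-3-(TBS-oxy)-2-[(PMB-oxy)methyl]prop-1-enyl group; on C7 the (Z)-1-hydroxy-3-iodobut-2-enyl group; C6, C7, C8 arranged as in 37 | I/C(C)=C\[C@@H](O)[C@@H]1C(=C)C(=O)O[C@H]1/C=C(/CO[Si](C)(C)C(C)(C)C)COCc2ccc(OC)cc2 | intermediate
25 | angelic acid, (Z)-2-methylbut-2-enoic acid | C/C=C(/C)C(=O)O | starting material
26 | angelic 2,4,6-trichlorobenzoic anhydride | C/C=C(/C)C(=O)OC(=O)c1c(Cl)cc(Cl)cc1Cl | intermediate
27 | C8 angelate of 24 (Z-alkenyl iodide at C10, C3 PMB ether, C15 TBS ether) | I/C(C)=C\[C@@H](OC(=O)/C(C)=C\C)[C@@H]1C(=C)C(=O)O[C@H]1/C=C(/CO[Si](C)(C)C(C)(C)C)COCc2ccc(OC)cc2 | intermediate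
28 | tributyl(1-ethoxyvinyl)stannane | CCCC[Sn](CCCC)(CCCC)C(=C)OCC | starting material
29 | 2-ethoxydiene: 1-ethoxyvinyl group (C1, C2) on C10 cis to C8; otherwise as 27 | C=C(OCC)/C(C)=C\[C@@H](OC(=O)/C(C)=C\C)[C@@H]1C(=C)C(=O)O[C@H]1/C=C(/CO[Si](C)(C)C(C)(C)C)COCc2ccc(OC)cc2 | intermediate
30 | C2-bromomethyl (Z)-enone with C8 angelate, C3 PMB ether, C15 TBS ether | BrCC(=O)/C(C)=C\[C@@H](OC(=O)/C(C)=C\C)[C@@H]1C(=C)C(=O)O[C@H]1/C=C(/CO[Si](C)(C)C(C)(C)C)COCc2ccc(OC)cc2 | intermediate
31 | C2-bromomethyl (Z)-enone with free C3 hydroxyl, C8 angelate, C15 TBS ether | BrCC(=O)/C(C)=C\[C@@H](OC(=O)/C(C)=C\C)[C@@H]1C(=C)C(=O)O[C@H]1/C=C(/CO[Si](C)(C)C(C)(C)C)CO | intermediate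
32 | seco C2-bromomethyl (Z)-enone and C3 (Z)-enal with lactone, C8 angelate and C15 TBS ether | BrCC(=O)/C(C)=C\[C@@H](OC(=O)/C(C)=C\C)[C@@H]1C(=C)C(=O)O[C@H]1/C=C(/CO[Si](C)(C)C(C)(C)C)C=O | intermediate
33 | trivalent chromium enolate of 32 (O-bound, nucleophilic at C2) | C=C(O[Cr](Cl)Cl)/C(C)=C\[C@@H](OC(=O)/C(C)=C\C)[C@@H]1C(=C)C(=O)O[C@H]1/C=C(/CO[Si](C)(C)C(C)(C)C)C=O | intermediate
34 | ten-membered (3S)-C3-hydroxy C1-ketone with C15 TBS ether | C=C1C(=O)O[C@H]2/C=C(/CO[Si](C)(C)C(C)(C)C)[C@@H](O)CC(=O)/C(C)=C\[C@@H](OC(=O)/C(C)=C\C)[C@H]12 | intermediate
35 | O3 hemiacetal of 34 with acetaldehyde (samarium-bound in the flask) | C=C1C(=O)O[C@H]2/C=C(/CO[Si](C)(C)C(C)(C)C)[C@@H](OC(C)O)CC(=O)/C(C)=C\[C@@H](OC(=O)/C(C)=C\C)[C@H]12 | intermediate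
36 | C15 TBS ether of the target (C3 acetate, free 1S alcohol) | C=C1C(=O)O[C@H]2/C=C(/CO[Si](C)(C)C(C)(C)C)[C@@H](OC(C)=O)C[C@H](O)/C(C)=C\[C@@H](OC(=O)/C(C)=C\C)[C@H]12 | intermediate
37 | CNP0153210.4, (1S,3S,6S,7S,8R) in the numbering used here | C=C1C(=O)O[C@H]2/C=C(/CO)[C@@H](OC(C)=O)C[C@H](O)/C(C)=C\[C@@H](OC(=O)/C(C)=C\C)[C@H]12 | target

## Step count and least certain steps

Total: 22 steps. Longest linear sequence: 18 steps (steps 1, 2, 4, 5, 7–11, 14–22).

Step 20 (key step). The ring closure may be too slow against transannular strain, so that the chromium enolate is lost by protonation (net debromination) or by intermolecular aldol addition. The facial selectivity at C3 may also be low, since only the ring-forming conformation controls it. Fallback: close the same C2–C3 bond by a boron aldol reaction, setting out from 29. Hydrolysis of the enol ether (PPTS, wet acetone) gives the methyl ketone PMB ether F1; DDQ gives the methyl ketone alcohol F2; MnO2 gives the seco methyl ketone enal F3. Diisopinocampheylboron chloride and Et3N at high dilution then enolise the methyl ketone on the methyl side, and the covalent boron enolate, which has no protonation pathway and persists until it cyclises, adds to the C3 aldehyde. A non-oxidative work-up (diethanolamine) returns the route at 34. The chiral ligands on boron add reagent control to the choice of aldehyde face, and either antipode of the reagent can be used.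

Step 14. Diastereoselection at C8 may be poor if the allylzinc reacts through an open transition state in the aqueous medium. Fallback: setting out from 18 and 22, the C8-epimeric alcohol F4 is separated and esterified with 25 under Mitsunobu conditions (PPh3, diisopropyl azodicarboxylate, toluene, 0 °C). Inversion at C8 gives 27 directly, where the route is rejoined. Direct SN2 displacement should prevail over allylic transposition because the distal olefin carbon C10 is fully substituted and bears iodine.

Step 16. Zerovalent palladium may ionise the allylic angelate or the allylic lactone C–O bond, with loss or scrambling of C8 or C6, if transmetalation is slow. Fallback without palladium, setting out from 18: commercial (Z)-3-methylpent-2-en-4-yn-1-ol is oxidised with MnO2 to (Z)-3-methylpent-2-en-4-ynal F5. Zinc-mediated Barbier allylation of F5 with 18 (as in step 14) gives the enyne alcohol F6, and esterification with 25 through 26 (as in step 15) gives the enyne angelate F7. NBS with catalytic AgNO3 in acetone converts the terminal alkyne to the bromoalkyne F8. Hydration catalysed by Ph3PAuNTf2 in wet dioxane, with water adding at the internal carbon, gives the bromomethyl ketone 30, where the route is rejoined. The gold catalyst is used only after O8 is acylated, because the free cis-enynol would cycloisomerise to a furan.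

Step 21. The Lewis-acidic samarium alkoxide of the aldol may undergo retro-aldol reopening of the strained ring, or residual divalent samarium may reduce the γ-acyloxy enone by electron transfer. Fallback: separate acylation and reduction, setting out from 34. Ac2O and pyridine at 0 °C give the C3 acetate C1 ketone F9. Corey–Bakshi–Shibata reduction with the (R)-B-methyl oxazaborolidine derived from diphenylprolinol and catecholborane in toluene at −78 °C reduces the C1 carbonyl 1,2 under reagent control, the alkenyl arm C10 acting as the large group, and gives the 1S alcohol 36, where the route is rejoined.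

## Further compounds

F1 | step 20 | C1 methyl (Z)-enone with C8 angelate, C3 PMB ether and C15 TBS ether | CC(=O)/C(C)=C\[C@@H](OC(=O)/C(C)=C\C)[C@@H]1C(=C)C(=O)O[C@H]1/C=C(/CO[Si](C)(C)C(C)(C)C)COCc2ccc(OC)cc2
F2 | step 20 | C1 methyl (Z)-enone with free C3 hydroxyl | CC(=O)/C(C)=C\[C@@H](OC(=O)/C(C)=C\C)[C@@H]1C(=C)C(=O)O[C@H]1/C=C(/CO[Si](C)(C)C(C)(C)C)CO
F3 | step 20 | seco C1 methyl (Z)-enone and C3 (Z)-enal | CC(=O)/C(C)=C\[C@@H](OC(=O)/C(C)=C\C)[C@@H]1C(=C)C(=O)O[C@H]1/C=C(/CO[Si](C)(C)C(C)(C)C)C=O
F4 | step 14 | C8 epimer of alcohol 24 | I/C(C)=C\[C@H](O)[C@@H]1C(=C)C(=O)O[C@H]1/C=C(/CO[Si](C)(C)C(C)(C)C)COCc2ccc(OC)cc2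
F5 | step 16 | (Z)-3-methylpent-2-en-4-ynal | C#C/C(C)=C\C=O
F6 | step 16 | C8 alcohol with (Z)-enyne in place of the alkenyl iodide | C#C/C(C)=C\[C@@H](O)[C@@H]1C(=C)C(=O)O[C@H]1/C=C(/CO[Si](C)(C)C(C)(C)C)COCc2ccc(OC)cc2
F7 | step 16 | C8 angelate of the (Z)-enyne | C#C/C(C)=C\[C@@H](OC(=O)/C(C)=C\C)[C@@H]1C(=C)C(=O)O[C@H]1/C=C(/CO[Si](C)(C)C(C)(C)C)COCc2ccc(OC)cc2
F8 | step 16 | 1-bromoalkyne of the (Z)-enyne angelate | BrC#C/C(C)=C\[C@@H](OC(=O)/C(C)=C\C)[C@@H]1C(=C)C(=O)O[C@H]1/C=C(/CO[Si](C)(C)C(C)(C)C)COCc2ccc(OC)cc2
F9 | step 21 | ten-membered C3 acetate C1 ketone with C15 TBS ether | C=C1C(=O)O[C@H]2/C=C(/CO[Si](C)(C)C(C)(C)C)[C@@H](OC(C)=O)CC(=O)/C(C)=C\[C@@H](OC(=O)/C(C)=C\C)[C@H]12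
A1 | alternative 1 | ten-membered carbocycle with free C8 hydroxyl and C11=C13 methylene (O6 and O12 as TES ethers, O1 and O15 as TBS ethers, O3 as PMB ether) | C=C(CO[Si](CC)(CC)CC)[C@@H]1[C@@H](O[Si](CC)(CC)CC)/C=C(/CO[Si](C)(C)C(C)(C)C)[C@@H](OCc2ccc(OC)cc2)C[C@H](O[Si](C)(C)C(C)(C)C)/C(C)=C\[C@H]1O
A2 | alternative 2 | ten-membered Z,Z-dienedione with ketones at C1 and C6 (C3 acetate, C8 angelate, C12 methyl ester, C15 TBS ether) | C=C(C(=O)OC)[C@@H]1C(=O)/C=C(/CO[Si](C)(C)C(C)(C)C)[C@@H](OC(C)=O)CC(=O)/C(C)=C\[C@H]1OC(=O)/C(C)=C\C
A3 | alternative 3 | ten-membered ring with C15 as methyl ester on the C4=C5 olefin (free C3 hydroxyl, O1 TBS, O6 and O12 TES, O8 PMB) | C=C(CO[Si](CC)(CC)CC)[C@@H]1[C@@H](O[Si](CC)(CC)CC)/C=C(/C(=O)OC)[C@@H](O)C[C@H](O[Si](C)(C)C(C)(C)C)/C(C)=C\[C@H]1OCc2ccc(OC)cc2
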